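The macrocycle is opened at the saturated B–C bridge (McMurry coupling, then hydrogenation), but the route rests on taking ring B itself apart. Ring B is a para-phenylene whose only substituents are the ether oxygen to ring A and, on the para carbon, the bridge CH2. Its six carbons map onto C3–C6 of methyl coumalate plus the two carbons of an O-aryl alkyne. One inverse-demand [4+2] cycloaddition with CO2 extrusion therefore builds ring B, turns the ynol ether oxygen into the A–O–B diaryl ether link and places the ester para to it. The precursor is the ring A ethynyl ether that already carries the A–D ethano bridge, the D–O–C ether and ring C's aldehyde as a dioxolane.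

Key step: step 8

Ring labels: A = the 3-aryloxy-4,5-dihydroxyphenyl ring; B = the 1,4-phenylene; C = the 2-aryloxy-3,4-dihydroxyphenyl ring; D = the 1,2-phenylene without hydroxyl.

Assumption: (2-hydroxybenzyl)triphenylphosphonium bromide is taken as a catalogue reagent, and both stilbene double bonds are carried as E/Z mixtures because each is hydrogenated later.

Step 1
Reactants: 1 3-hydroxy-4,5-dimethoxybenzaldehyde
Product: 2 3-(benzyloxy)-4,5-dimethoxybenzaldehyde
Conditions: BnBr, K2CO3, DMF, rt
Reagents that add atoms: benzyl bromide, BrCc1ccccc1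
Why: Williamson ether synthesis on the phenoxide masks the ring A phenol so that only the ring D phenol is free for the later arylation, with a group that the stilbene hydrogenation removes at no extra cost.

Step 2
Reactants: 2 3-(benzyloxy)-4,5-dimethoxybenzaldehyde; 3 (2-hydroxybenzyl)triphenylphosphonium bromide
Product: 5 2-[2-(3-benzyloxy-4,5-dimethoxyphenyl)ethenyl]phenol (E/Z mixture), via ylide phenoxide 4 (not isolated)
Conditions: 3, KOtBu (2.2 equiv), THF, 0 °C; then 2, 0 °C → rt; dilute HCl work-up
Reagents that add atoms: none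
Why: Wittig olefination in which two equivalents of base give the phenoxide ylide 4, a semi-stabilised benzylic ylide that should condense cleanly with the non-enolisable aldehyde 2, the alkene geometry being irrelevant.

Step 3
Reactants: 5 2-[2-(3-benzyloxy-4,5-dimethoxyphenyl)ethenyl]phenol; 6 2-fluoro-3,4-dimethoxybenzaldehyde
Product: 7 2-{2-[2-(3-benzyloxy-4,5-dimethoxyphenyl)ethenyl]phenoxy}-3,4-dimethoxybenzaldehyde (E/Z mixture)
Conditions: K2CO3, DMF, 120 °C
Reagents that add atoms: none
Why: Nucleophilic aromatic substitution (addition–elimination) in which the ortho-formyl group stabilises the Meisenheimer adduct and fluoride leaves, so the ring D phenoxide, the only free phenol present, should form the D–O–C ether.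

Step 4
Reactants: 7 2-{2-[2-(3-benzyloxy-4,5-dimethoxyphenyl)ethenyl]phenoxy}-3,4-dimethoxybenzaldehyde
Product: 8 2-(2-{2-[2-(3-benzyloxy-4,5-dimethoxyphenyl)ethenyl]phenoxy}-3,4-dimethoxyphenyl)-1,3-dioxolane (E/Z mixture)
Conditions: HOCH2CH2OH, p-TsOH·H2O (cat.), toluene, reflux, Dean–Stark trap
Reagents that add atoms: ethylene glycol, OCCO
Why: Acid-catalysed acetalisation driven by azeotropic water removal masks the ring C aldehyde against the hydrogenation and the organolithium step, and benzyl ether and stilbene are inert to catalytic acid.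

Step 5
Reactants: 8 2-(2-{2-[2-(3-benzyloxy-4,5-dimethoxyphenyl)ethenyl]phenoxy}-3,4-dimethoxyphenyl)-1,3-dioxolane
Product: 9 5-(2-{2-[6-(1,3-dioxolan-2-yl)-2,3-dimethoxyphenoxy]phenyl}ethyl)-2,3-dimethoxyphenol
Conditions: H2 (1 atm), 10% Pd/C, NaHCO3 (solid), EtOAc, rt
Reagents that add atoms: none
Why: Catalytic hydrogenation saturates the stilbene and hydrogenolysis cleaves the aryl benzyl ether in the same operation, while the dioxolane, which must be ionised by acid before its C–O bond can be hydrogenolysed, should persist in the buffered neutral medium.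

Step 6
Reactants: 9 5-(2-{2-[6-(1,3-dioxolan-2-yl)-2,3-dimethoxyphenoxy]phenyl}ethyl)-2,3-dimethoxyphenol; 10 trichloroethylene
Product: 12 2-{2-[2-(2-{3-[(E)-1,2-dichloroethenyloxy]-4,5-dimethoxyphenyl}ethyl)phenoxy]-3,4-dimethoxyphenyl}-1,3-dioxolane, via dichloroacetylene 11 (not isolated)
Conditions: K2CO3, DMF, 70 °C, closed system under N2
Reagents that add atoms: none
Why: Vinylic substitution by elimination–addition, in which the base dehydrochlorinates trichloroethylene to dichloroacetylene and the ring A phenoxide adds to it in anti fashion to give the (E)-1,2-dichlorovinyl ether, the acetal being inert to base.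

Step 7
Reactants: 12 2-{2-[2-(2-{3-[(E)-1,2-dichloroethenyloxy]-4,5-dimethoxyphenyl}ethyl)phenoxy]-3,4-dimethoxyphenyl}-1,3-dioxolane
Product: 15 2-[2-(2-{2-[3-(ethynyloxy)-4,5-dimethoxyphenyl]ethyl}phenoxy)-3,4-dimethoxyphenyl]-1,3-dioxolane, via chloroalkyne 13 (not isolated), via lithium acetylide 14 (not isolated)
Conditions: n-BuLi (2.3 equiv), THF, −78 °C; then H2O/THF, −78 → 0 °C; used at once as a cold solution
Reagents that add atoms: none
Why: Dehydrochlorination followed by halogen–lithium exchange, in which n-BuLi removes the acidic vinylic proton, β-elimination of LiCl gives chloroalkyne 13, a second equivalent exchanges Cl for Li to give 14, and protonation at −78 °C should free the terminal ynol ether before acetal C–H or arene metalation can compete.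

Step 8
Reactants: 15 2-[2-(2-{2-[3-(ethynyloxy)-4,5-dimethoxyphenyl]ethyl}phenoxy)-3,4-dimethoxyphenyl]-1,3-dioxolane; 16 methyl coumalate
Product: 18 methyl 4-[5-(2-{2-[6-(1,3-dioxolan-2-yl)-2,3-dimethoxyphenoxy]phenyl}ethyl)-2,3-dimethoxyphenoxy]benzoate, via bicyclic lactone 17 (not isolated)
Conditions: 16 (2 equiv), toluene, 100 °C, sealed base-washed tube, 15 added slowly
Reagents that add atoms: none
Why: Proposed new method: methyl coumalate is an electron-poor 2-pyrone diene with its largest LUMO coefficient at C6, and the ynol ether of 15 is polarised so that its terminal carbon is the nucleophilic end, so a strongly asynchronous inverse-demand [4+2] cycloaddition should join the terminal carbon to C6 and the oxygen-bearing carbon to C3, giving bridged lactone 17. Retro-[4+2] loss of CO2 from 17 is driven by aromatisation and needs no oxidant because the 2π partner is an alkyne. The closest known reactions are the thermal cycloadditions of coumalate esters with enol ethers, ketene acetals, enamines and ynamines that end in benzoates after CO2 loss; a terminal aryloxyacetylene has not been shown as the partner. Ring B is closed by intermolecular [4+2] annulation (two C–C bonds, four carbons from the pyrone and two from the alkyne), and no stereocentre remains because the two bridgehead centres of 17 vanish on aromatisation. The step needs para regiochemistry (aryloxy carbon opposite the ester-bearing carbon), which the matched polarisation of ynol ether and pyrone C6 should secure, and it needs the alkyne to survive heating, which the lack of a β-hydrogen on the aryl ether (no retro-ene route to a ketene) and slow addition to excess pyrone should favour.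

Step 9
Reactants: 18 methyl 4-[5-(2-{2-[6-(1,3-dioxolan-2-yl)-2,3-dimethoxyphenoxy]phenyl}ethyl)-2,3-dimethoxyphenoxy]benzoate
Product: 20 2-[2-(2-{3-[4-(hydroxymethyl)phenoxy]-4,5-dimethoxyphenyl}ethyl)phenoxy]-3,4-dimethoxybenzaldehyde, via alcohol acetal 19 (not isolated)
Conditions: LiAlH4, THF, 0 °C; then 1 M aq HCl, THF, rt
Reagents that add atoms: water, O
Why: Hydride reduction takes the aryl ester to the benzylic alcohol without touching acetal or diaryl ethers, and the acidic work-up then hydrolyses the dioxolane (acetal hydrolysis) to free the ring C aldehyde.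

Step 10
Reactants: 20 2-[2-(2-{3-[4-(hydroxymethyl)phenoxy]-4,5-dimethoxyphenyl}ethyl)phenoxy]-3,4-dimethoxybenzaldehyde
Product: 21 2-[2-(2-{3-(4-formylphenoxy)-4,5-dimethoxyphenyl}ethyl)phenoxy]-3,4-dimethoxybenzaldehyde
Conditions: activated MnO2 (excess), CH2Cl2, rt
Reagents that add atoms: none
Why: Benzylic oxidation with MnO2 stops at the aldehyde and leaves the existing formyl group and the ethers untouched, giving the dialdehyde.

Step 11
Reactants: 21 2-[2-(2-{3-(4-formylphenoxy)-4,5-dimethoxyphenyl}ethyl)phenoxy]-3,4-dimethoxybenzaldehyde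
Product: 22 macrocyclic stilbene, the tetra-O-methyl ether of the target with CH=CH in place of the B–C ethano bridge (E/Z mixture)
Conditions: TiCl3, Zn–Cu couple, DME, reflux; 21 added by syringe pump (high dilution)
Reagents that add atoms: none
Why: Intramolecular McMurry coupling, in which low-valent titanium reductively couples the two aryl aldehydes and deoxygenates the coupled product to the alkene, high dilution favouring the 17-membered ring, a closure of the kind established for macrocyclic bis(bibenzyl) ethers.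

Step 12
Reactants: 22 macrocyclic stilbene
Product: 23 tetra-O-methyl ether of the target (both bridges CH2CH2)
Conditions: H2 (1 atm), 10% Pd/C, EtOAc, rt
Reagents that add atoms: none
Why: Catalytic hydrogenation of the stilbene double bond, either geometry, should give the saturated bridge without affecting diaryl or methyl ethers.

Step 13
Reactants: 23 tetra-O-methyl ether of the target
Product: 24 target CNP0114693.0
Conditions: BBr3 (8 equiv), CH2Cl2, −78 °C → rt; then H2O, work-up under N2
Reagents that add atoms: none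
Why: Lewis-acid ether cleavage in which BBr3 should remove all four aryl methyl groups as MeBr through the borate esters, while the diaryl ether links, lacking an sp3 carbon for bromide attack, remain.

Compound list
1 | 3-hydroxy-4,5-dimethoxybenzaldehyde | COc1cc(C=O)cc(O)c1OC | starting material
2 | 3-(benzyloxy)-4,5-dimethoxybenzaldehyde | COc1cc(C=O)cc(OCc2ccccc2)c1OC | intermediate
3 | (2-hydroxybenzyl)triphenylphosphonium bromide | [Br-].Oc1ccccc1C[P+](c1ccccc1)(c1ccccc1)c1ccccc1 | starting material
4 | potassium 2-[(triphenylphosphoranylidene)methyl]phenolate (ylide phenoxide, not isolated) | [K+].[O-]c1ccccc1C=P(c1ccccc1)(c1ccccc1)c1ccccc1 | intermediate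
5 | 2-[2-(3-benzyloxy-4,5-dimethoxyphenyl)ethenyl]phenol, E/Z mixture (geometry left open) | Oc1ccccc1C=Cc1cc(OC)c(OC)c(OCc2ccccc2)c1 | intermediate
6 | 2-fluoro-3,4-dimethoxybenzaldehyde | COc1ccc(C=O)c(F)c1OC | starting material
7 | 2-{2-[2-(3-benzyloxy-4,5-dimethoxyphenyl)ethenyl]phenoxy}-3,4-dimethoxybenzaldehyde, E/Z mixture | COc1ccc(C=O)c(Oc2ccccc2C=Cc2cc(OC)c(OC)c(OCc3ccccc3)c2)c1OC | intermediate
8 | 2-(2-{2-[2-(3-benzyloxy-4,5-dimethoxyphenyl)ethenyl]phenoxy}-3,4-dimethoxyphenyl)-1,3-dioxolane, E/Z mixture | COc1ccc(C2OCCO2)c(Oc2ccccc2C=Cc2cc(OC)c(OC)c(OCc3ccccc3)c2)c1OC | intermediate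
9 | 5-(2-{2-[6-(1,3-dioxolan-2-yl)-2,3-dimethoxyphenoxy]phenyl}ethyl)-2,3-dimethoxyphenol | COc1ccc(C2OCCO2)c(Oc2ccccc2CCc2cc(OC)c(OC)c(O)c2)c1OC | intermediate
10 | trichloroethylene | ClC=C(Cl)Cl | starting material
11 | dichloroacetylene (not isolated) | ClC#CCl | intermediate
12 | 2-{2-[2-(2-{3-[(E)-1,2-dichloroethenyloxy]-4,5-dimethoxyphenyl}ethyl)phenoxy]-3,4-dimethoxyphenyl}-1,3-dioxolane | COc1ccc(C2OCCO2)c(Oc2ccccc2CCc2cc(OC)c(OC)c(O/C(Cl)=C\Cl)c2)c1OC | intermediate
13 | 2-[2-(2-{2-[3-(chloroethynyloxy)-4,5-dimethoxyphenyl]ethyl}phenoxy)-3,4-dimethoxyphenyl]-1,3-dioxolane (not isolated) | COc1ccc(C2OCCO2)c(Oc2ccccc2CCc2cc(OC)c(OC)c(OC#CCl)c2)c1OC | intermediate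
14 | lithium acetylide of 15 (not isolated) | COc1ccc(C2OCCO2)c(Oc2ccccc2CCc2cc(OC)c(OC)c(OC#C[Li])c2)c1OC | intermediate
15 | 2-[2-(2-{2-[3-(ethynyloxy)-4,5-dimethoxyphenyl]ethyl}phenoxy)-3,4-dimethoxyphenyl]-1,3-dioxolane | COc1ccc(C2OCCO2)c(Oc2ccccc2CCc2cc(OC)c(OC)c(OC#C)c2)c1OC | intermediate
16 | methyl coumalate (methyl 2-oxo-2H-pyran-5-carboxylate) | COC(=O)c1ccc(=O)oc1 | starting material
17 | methyl 7-aryloxy-3-oxo-2-oxabicyclo[2.2.2]octa-5,7-diene-6-carboxylate, aryl = ring A of 15; racemic, bridgeheads fixed by the bicycle (not isolated) | COc1ccc(C2OCCO2)c(Oc2ccccc2CCc2cc(OC)c(OC)c(OC3=CC4OC(=O)C3C=C4C(=O)OC)c2)c1OC | intermediate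
18 | methyl 4-[5-(2-{2-[6-(1,3-dioxolan-2-yl)-2,3-dimethoxyphenoxy]phenyl}ethyl)-2,3-dimethoxyphenoxy]benzoate | COC(=O)c1ccc(Oc2cc(CCc3ccccc3Oc3c(C4OCCO4)ccc(OC)c3OC)cc(OC)c2OC)cc1 | intermediate
19 | {4-[5-(2-{2-[6-(1,3-dioxolan-2-yl)-2,3-dimethoxyphenoxy]phenyl}ethyl)-2,3-dimethoxyphenoxy]phenyl}methanol (not isolated) | OCc1ccc(Oc2cc(CCc3ccccc3Oc3c(C4OCCO4)ccc(OC)c3OC)cc(OC)c2OC)cc1 | intermediate
20 | 2-[2-(2-{3-[4-(hydroxymethyl)phenoxy]-4,5-dimethoxyphenyl}ethyl)phenoxy]-3,4-dimethoxybenzaldehyde | OCc1ccc(Oc2cc(CCc3ccccc3Oc3c(C=O)ccc(OC)c3OC)cc(OC)c2OC)cc1 | intermediate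
21 | 2-[2-(2-{3-(4-formylphenoxy)-4,5-dimethoxyphenyl}ethyl)phenoxy]-3,4-dimethoxybenzaldehyde | O=Cc1ccc(Oc2cc(CCc3ccccc3Oc3c(C=O)ccc(OC)c3OC)cc(OC)c2OC)cc1 | intermediate
22 | macrocyclic stilbene: tetra-O-methyl ether of the target with CH=CH between rings B and C, E/Z mixture (geometry left open) | COc1cc2cc(c1OC)Oc1ccc(cc1)C=Cc1ccc(OC)c(OC)c1Oc1ccccc1CC2 | intermediate
23 | tetra-O-methyl ether of the target | COc1cc2cc(c1OC)Oc1ccc(cc1)CCc1ccc(OC)c(OC)c1Oc1ccccc1CC2 | intermediate
24 | CNP0114693.0: 17-membered bis(bibenzyl) with ether links A–O–B and C–O–D, ethano bridges B–C and D–A, catechol hydroxyls on rings A and C; no stereocentre | Oc1cc2cc(c1O)Oc1ccc(cc1)CCc1ccc(O)c(O)c1Oc1ccccc1CC2 | target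

Total step count: 13. Longest linear sequence: 13 steps (1 to 24); compounds 3, 6, 10 and 16 enter as purchased materials.

Steps most likely to fail

Step 8. The ynol ether may oligomerise at the temperature the cycloaddition needs, or the two partners may combine in the other orientation so that the ether oxygen ends meta to the ester. The fallback buys ring B and uses known chemistry. It sets out from phenol 9: nucleophilic aromatic substitution on 4-fluorobenzaldehyde (K2CO3, DMF, 130 °C) should give 4-[5-(2-{2-[6-(1,3-dioxolan-2-yl)-2,3-dimethoxyphenoxy]phenyl}ethyl)-2,3-dimethoxyphenoxy]benzaldehyde F1. Hydrolysis of its acetal with 1 M HCl in THF returns to the route at dialdehyde 21.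

Step 7. Excess n-BuLi may metalate the acetal C–H or an arene ring, and the terminal ynol ether may hydrate or polymerise during work-up and handling. The fallback avoids the ynol ether altogether. It sets out from phenol 9: an Ullmann-type C–O coupling with methyl 4-iodobenzoate (CuI, N,N-dimethylglycine, Cs2CO3, dioxane, 90 °C) should give the ester directly (no new compound, F0) and returns to the route at 18.

Step 11. Intermolecular carbonyl coupling to oligomers may outrun ring closure, or the reaction may stop at the pinacol stage. The fallback closes the ring by an intramolecular Wittig reaction. It sets out from hydroxy aldehyde 20: Appel bromination (CBr4, PPh3, CH2Cl2, 0 °C) should give 2-[2-(2-{3-[4-(bromomethyl)phenoxy]-4,5-dimethoxyphenyl}ethyl)phenoxy]-3,4-dimethoxybenzaldehyde F2. PPh3 in toluene at 80 °C should then give {4-[5-(2-{2-[6-formyl-2,3-dimethoxyphenoxy]phenyl}ethyl)-2,3-dimethoxyphenoxy]benzyl}triphenylphosphonium bromide F3. Slow addition of F3 to NaOMe in CH2Cl2 at high dilution returns to the route at macrocyclic stilbene 22.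

Further compounds
F1 | step 8 | 4-[5-(2-{2-[6-(1,3-dioxolan-2-yl)-2,3-dimethoxyphenoxy]phenyl}ethyl)-2,3-dimethoxyphenoxy]benzaldehyde | O=Cc1ccc(Oc2cc(CCc3ccccc3Oc3c(C4OCCO4)ccc(OC)c3OC)cc(OC)c2OC)cc1
F0 | step 7 | none | none
F2 | step 11 | 2-[2-(2-{3-[4-(bromomethyl)phenoxy]-4,5-dimethoxyphenyl}ethyl)phenoxy]-3,4-dimethoxybenzaldehyde | BrCc1ccc(Oc2cc(CCc3ccccc3Oc3c(C=O)ccc(OC)c3OC)cc(OC)c2OC)cc1
F3 | step 11 | {4-[5-(2-{2-[6-formyl-2,3-dimethoxyphenoxy]phenyl}ethyl)-2,3-dimethoxyphenoxy]benzyl}triphenylphosphonium bromide | [Br-].O=Cc1ccc(OC)c(OC)c1Oc1ccccc1CCc1cc(OC)c(OC)c(Oc2ccc(C[P+](c3ccccc3)(c3ccccc3)c3ccccc3)cc2)c1
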